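Ring A is built, not bought: the bonds C8–C8a, C8a–C4a and C6–C7 are disconnected so that C8, which lies between the oxygen-bearing C7 and C8a with the C5 methoxy para to it, is traced back to an alkyne carbon. One thermal benzannulation of a limonene-derived triisopropylsilyl ynol ether with 3-methoxycyclobutenone makes ring A with the complete side chain, its (R) stereocentre taken intact from the chiral pool, and delivers the C7 and C8a oxygens already differentiated (silyl ether versus free phenol). The precursor is an acyclic (R)-configured siloxyalkyne carrying isopropenyl and a triethylsilyl-protected tertiary alcohol arm.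

Key step: step 7

Remark: commercial (+)-limonene 1,2-oxide (the ring epoxide of (R)-limonene, sold as a cis/trans mixture) is used as the chiral-pool source; both epoxide diastereomers converge on the same keto aldehyde in step 1.
Remark: the (S) ligand in step 12 is chosen by analogy with the sense of induction known for this catalyst family on chalcone itself; if a first run shows the opposite sense, (R)-BINOL is used instead.
Remark: ring atoms are given in flavanone numbering (O1, C2–C8a; rings A, B, C) throughout.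

Step 1
Reactants: 1 (+)-limonene 1,2-oxide [(4R)-1-methyl-4-(prop-1-en-2-yl)-7-oxabicyclo[4.1.0]heptane, cis/trans mixture at C1/C2]
Product: 2 (3R)-6-oxo-3-(prop-1-en-2-yl)heptanal
Conditions: H5IO6 (1.2 equiv), THF/H2O, 0 °C to rt
Reagents that add atoms: water, O
Why: Periodic acid hydrolyses either epoxide diastereomer to the diol in the flask and cleaves it (Malaprade glycol cleavage), leaving the 1,1-disubstituted alkene and the stereocentre untouched.

Step 2
Reactants: 2 (3R)-6-oxo-3-(prop-1-en-2-yl)heptanal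
Product: 3 (5R)-5-(prop-1-en-2-yl)oct-7-yn-2-one
Conditions: dimethyl (1-diazo-2-oxopropyl)phosphonate (1.3 equiv), K2CO3 (2 equiv), MeOH, 0 °C to rt (aldehyde added last)
Reagents that add atoms: dimethyl (1-diazo-2-oxopropyl)phosphonate, COP(=O)(OC)C(=[N+]=[N-])C(C)=O
Why: The Ohira–Bestmann alkynylation is aldehyde-selective, so the methyl ketone survives, and the stereocentre is beta to the aldehyde and cannot epimerise.

Step 3
Reactants: 3 (5R)-5-(prop-1-en-2-yl)oct-7-yn-2-one
Product: 4 (5R)-2-methyl-5-(prop-1-en-2-yl)oct-7-yn-2-ol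
Conditions: MeMgBr (2.5 equiv), THF, −78 to 0 °C; aq. NH4Cl
Reagents that add atoms: methylmagnesium bromide, C[Mg]Br
Why: Grignard 1,2-addition to the methyl ketone gives the achiral dimethyl carbinol, the excess reagent covering any deprotonation of the terminal alkyne.

Step 4
Reactants: 4 (5R)-2-methyl-5-(prop-1-en-2-yl)oct-7-yn-2-ol
Product: 5 triethyl{[(5R)-2-methyl-5-(prop-1-en-2-yl)oct-7-yn-2-yl]oxy}silane
Conditions: TESOTf (1.3 equiv), 2,6-lutidine (2 equiv), CH2Cl2, −78 to 0 °C
Reagents that add atoms: triethylsilyl triflate, CC[Si](CC)(CC)OS(=O)(=O)C(F)(F)F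
Why: Silyl triflate silylation reliably caps the hindered tertiary alcohol, which would otherwise consume base and silyl triflate in step 5 and trap the ketenes of step 7.

Step 5
Reactants: 5 triethyl{[(5R)-2-methyl-5-(prop-1-en-2-yl)oct-7-yn-2-yl]oxy}silane
Product: 8 (5R)-2-methyl-5-(prop-1-en-2-yl)-2-(triethylsilyloxy)-8-(triisopropylsilyloxy)oct-7-yne (the siloxyalkyne), via alkynyllithium 6 (not isolated), via lithium ynolate 7 (not isolated)
Conditions: n-BuLi (1.05 equiv), THF, −78 °C; transfer into LiOOt-Bu [t-BuOOH (anhydrous, 1.1 equiv) + LiN(SiMe3)2 (1.15 equiv), THF, −78 °C]; 0 °C, 2 h; then TIPSOTf (1.2 equiv), −78 °C to rt; chromatography on Et3N-deactivated silica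
Reagents that add atoms: tert-butyl hydroperoxide, CC(C)(C)OO; triisopropylsilyl triflate, CC(C)[Si](OS(=O)(=O)C(F)(F)F)(C(C)C)C(C)C
Why: Oxidation of a lithium acetylide by LiOOt-Bu gives the lithium ynolate (acetylide oxidation), which the bulky silyl triflate captures on oxygen and not on carbon to give the isolable siloxyalkyne.

Step 6
Reactants: 9 cyclobutane-1,3-dione
Product: 10 3-methoxycyclobut-2-en-1-one
Conditions: TMSCHN2 (1.1 equiv, in hexanes), MeOH/Et2O, 0 °C
Reagents that add atoms: (trimethylsilyl)diazomethane, C[Si](C)(C)C=[N+]=[N-]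
Why: The dione is a strongly acidic vinylogous acid present as its enol, so the diazoalkane O-methylates it like a carboxylic acid, and the two equivalent carbonyls allow only one enol ether.

Step 7
Reactants: 8 (5R)-2-methyl-5-(prop-1-en-2-yl)-2-(triethylsilyloxy)-8-(triisopropylsilyloxy)oct-7-yne; 10 3-methoxycyclobut-2-en-1-one
Product: 15 5-methoxy-2-[(2R)-5-methyl-2-(prop-1-en-2-yl)-5-(triethylsilyloxy)hexyl]-3-(triisopropylsilyloxy)phenol, via vinylketene 11 (not isolated), via vinylcyclobutenone 12 (not isolated), via dienylketene 13 (not isolated), via cyclohexadienone 14 (not isolated)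
Conditions: 10 (1.3 equiv, added in portions), toluene, sealed tube, 80 °C then 110 °C
Reagents that add atoms: none
Why: Heating opens 10 by 4π electrocyclic ring opening to the 3-methoxy vinylketene 11, whose ketene C=C adds [2+2] to the ynol ether with the electrophilic ketene carbonyl carbon bonding to the nucleophilic, alkyl-bearing alkyne carbon (forming C8–C8a and C6–C7) to give 12. Cyclobutenone 12 reopens to dienylketene 13, which closes ring A by thermal 6π electrocyclisation (forming C8a–C4a) to dienone 14, and tautomerisation gives the phenol. The closest known reaction type is the Danheiser benzannulation of cyclobutenones with siloxyalkynes, which gives resorcinol monosilyl ethers. No stereocentre is created, and the existing one is separated from the reacting alkyne by a CH2 and bears no acidic hydrogen, so it passes through the neutral thermal cascade unchanged. The selectivity needed is the regiochemistry of the [2+2], secured by the oxygen-polarised siloxyalkyne: the chain lands on C8 between the two oxygenated carbons, the methoxy para to it at C5, the ketene oxygen becomes the free C8a phenol and the alkyne oxygen stays as the C7 silyl ether.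

Step 8
Reactants: 15 5-methoxy-2-[(2R)-5-methyl-2-(prop-1-en-2-yl)-5-(triethylsilyloxy)hexyl]-3-(triisopropylsilyloxy)phenol
Product: 16 5-methoxy-1-(methoxymethoxy)-2-[(2R)-5-methyl-2-(prop-1-en-2-yl)-5-(triethylsilyloxy)hexyl]-3-(triisopropylsilyloxy)benzene
Conditions: NaH (1.3 equiv), MOMCl (1.3 equiv), THF/DMF, 0 °C to rt
Reagents that add atoms: chloromethyl methyl ether, COCCl
Why: Williamson-type O-alkylation of the only free phenol installs a methoxymethyl ether that later serves both as ortho-metalation director and as the acid-labile mask of the ring-closing oxygen.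

Step 9
Reactants: 17 2,4-dihydroxybenzaldehyde
Product: 18 2,4-bis(triisopropylsilyloxy)benzaldehyde
Conditions: TIPSOTf (2.3 equiv), Et3N (3 equiv), CH2Cl2, 0 °C to rt
Reagents that add atoms: triisopropylsilyl triflate, CC(C)[Si](OS(=O)(=O)C(F)(F)F)(C(C)C)C(C)C
Why: Silyl triflate silylation caps both phenols, including the hydrogen-bonded ortho one, with a bulky group that tolerates the organolithium, peroxide and acid steps ahead.

Step 10
Reactants: 18 2,4-bis(triisopropylsilyloxy)benzaldehyde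
Product: 19 (E)-3-[2,4-bis(triisopropylsilyloxy)phenyl]-N-methoxy-N-methylprop-2-enamide
Conditions: diethyl [2-(methoxy(methyl)amino)-2-oxoethyl]phosphonate (1.2 equiv), NaH (1.2 equiv), THF, 0 °C to rt
Reagents that add atoms: diethyl [2-(methoxy(methyl)amino)-2-oxoethyl]phosphonate, CCOP(=O)(OCC)CC(=O)N(C)OC
Why: Horner–Wadsworth–Emmons olefination with the stabilised phosphonate anion gives the (E)-cinnamoyl Weinreb amide.

Step 11
Reactants: 16 5-methoxy-1-(methoxymethoxy)-2-[(2R)-5-methyl-2-(prop-1-en-2-yl)-5-(triethylsilyloxy)hexyl]-3-(triisopropylsilyloxy)benzene; 19 (E)-3-[2,4-bis(triisopropylsilyloxy)phenyl]-N-methoxy-N-methylprop-2-enamide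
Product: 22 (E)-3-[2,4-bis(triisopropylsilyloxy)phenyl]-1-{6-methoxy-2-(methoxymethoxy)-3-[(2R)-5-methyl-2-(prop-1-en-2-yl)-5-(triethylsilyloxy)hexyl]-4-(triisopropylsilyloxy)phenyl}prop-2-en-1-one, via aryllithium 20 (not isolated), via tetrahedral lithium adduct 21 (not isolated)
Conditions: n-BuLi (1.05 equiv), THF, 0 °C, 1 h; then 19 (1.3 equiv), −78 to 0 °C; aq. NH4Cl
Reagents that add atoms: none
Why: Directed ortho-metalation takes place at the only ring hydrogen flanked by two directing groups (OMOM and OMe, i.e. C4a), and the aryllithium acylates the Weinreb amide through a chelated adduct that releases the (E)-enone only on work-up (Weinreb ketone synthesis), which excludes over-addition.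

Step 12
Reactants: 22 (E)-3-[2,4-bis(triisopropylsilyloxy)phenyl]-1-{6-methoxy-2-(methoxymethoxy)-3-[(2R)-5-methyl-2-(prop-1-en-2-yl)-5-(triethylsilyloxy)hexyl]-4-(triisopropylsilyloxy)phenyl}prop-2-en-1-one
Product: 23 {(2R,3S)-3-[2,4-bis(triisopropylsilyloxy)phenyl]oxiran-2-yl}{6-methoxy-2-(methoxymethoxy)-3-[(2R)-5-methyl-2-(prop-1-en-2-yl)-5-(triethylsilyloxy)hexyl]-4-(triisopropylsilyloxy)phenyl}methanone
Conditions: La(O-i-Pr)3 (20 mol%), (S)-BINOL (20 mol%), Ph3As=O (20 mol%), t-BuOOH (1.5 equiv, in decane), 4 Å molecular sieves, THF, rt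
Reagents that add atoms: tert-butyl hydroperoxide, CC(C)(C)OO
Why: Nucleophilic (Weitz–Scheffer-type) epoxidation by the lanthanum–BINOL peroxide attacks only the electron-poor enone and not the isopropenyl group, the chiral catalyst (not the remote side-chain centre) selects the enone face to give the (αR,βS) epoxide, and the trans geometry follows from the (E)-enone.

Step 13
Reactants: 23 {(2R,3S)-3-[2,4-bis(triisopropylsilyloxy)phenyl]oxiran-2-yl}{6-methoxy-2-(methoxymethoxy)-3-[(2R)-5-methyl-2-(prop-1-en-2-yl)-5-(triethylsilyloxy)hexyl]-4-(triisopropylsilyloxy)phenyl}methanone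
Product: 26 (2R,3R)-2-[2,4-bis(triisopropylsilyloxy)phenyl]-3-hydroxy-8-[(2R)-5-hydroxy-5-methyl-2-(prop-1-en-2-yl)hexyl]-5-methoxy-7-(triisopropylsilyloxy)chroman-4-one, via TES-free epoxide 24 (not isolated), via phenol epoxide 25 (not isolated)
Conditions: HCl (1.25 M in MeOH), THF co-solvent, 40 °C
Reagents that add atoms: none
Why: Acid methanolysis removes the tertiary TES ether and the MOM group, and the freed C8a phenol opens the protonated epoxide at the benzylic carbon with inversion (6-endo epoxide opening, favoured over 5-exo by benzylic stabilisation), so C3 keeps the epoxide configuration (R) and C2 becomes R, giving the 2,3-trans flavanonol, which is also the isomer any ionised pathway at C2 would converge on.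

Step 14
Reactants: 26 (2R,3R)-2-[2,4-bis(triisopropylsilyloxy)phenyl]-3-hydroxy-8-[(2R)-5-hydroxy-5-methyl-2-(prop-1-en-2-yl)hexyl]-5-methoxy-7-(triisopropylsilyloxy)chroman-4-one
Product: 27 (2R,3R)-2-(2,4-dihydroxyphenyl)-3,7-dihydroxy-8-[(2R)-5-hydroxy-5-methyl-2-(prop-1-en-2-yl)hexyl]-5-methoxychroman-4-one (CID44584091)
Conditions: TBAF (4 equiv), AcOH (4 equiv), THF, 0 °C
Reagents that add atoms: none
Why: Fluoride-mediated desilylation cleaves the three aryl silyl ethers, while the acetic acid buffer keeps the phenols protonated and so suppresses base-induced ring opening or C2 epimerisation of the flavanonol.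

Compound list

1 | (+)-limonene 1,2-oxide, (4R)-1-methyl-4-(prop-1-en-2-yl)-7-oxabicyclo[4.1.0]heptane, cis/trans mixture at C1/C2 | C=C(C)[C@@H]1CCC2(C)OC2C1 | starting material
2 | (3R)-6-oxo-3-(prop-1-en-2-yl)heptanal | C=C(C)[C@H](CCC(C)=O)CC=O | intermediate
3 | (5R)-5-(prop-1-en-2-yl)oct-7-yn-2-one | C=C(C)[C@H](CCC(C)=O)CC#C | intermediate
4 | (5R)-2-methyl-5-(prop-1-en-2-yl)oct-7-yn-2-ol | C=C(C)[C@H](CCC(C)(C)O)CC#C | intermediate
5 | triethyl{[(5R)-2-methyl-5-(prop-1-en-2-yl)oct-7-yn-2-yl]oxy}silane | C=C(C)[C@H](CCC(C)(C)O[Si](CC)(CC)CC)CC#C | intermediate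
6 | alkynyllithium of 5 (not isolated) | C=C(C)[C@H](CCC(C)(C)O[Si](CC)(CC)CC)CC#C[Li] | intermediate
7 | lithium ynolate, lithium (4R)-7-methyl-4-(prop-1-en-2-yl)-7-(triethylsilyloxy)oct-1-yn-1-olate (not isolated) | C=C(C)[C@H](CCC(C)(C)O[Si](CC)(CC)CC)CC#CO[Li] | intermediate
8 | (5R)-2-methyl-5-(prop-1-en-2-yl)-2-(triethylsilyloxy)-8-(triisopropylsilyloxy)oct-7-yne | C=C(C)[C@H](CCC(C)(C)O[Si](CC)(CC)CC)CC#CO[Si](C(C)C)(C(C)C)C(C)C | intermediate
9 | cyclobutane-1,3-dione (present as its enol) | O=C1CC(=O)C1 | starting material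
10 | 3-methoxycyclobut-2-en-1-one | COC1=CC(=O)C1 | intermediate
11 | 3-methoxybuta-1,3-dien-1-one, the 3-methoxy vinylketene (not isolated) | C=C(OC)C=C=O | intermediate
12 | 4-(1-methoxyethenyl)-2-[(2R)-5-methyl-2-(prop-1-en-2-yl)-5-(triethylsilyloxy)hexyl]-3-(triisopropylsilyloxy)cyclobut-2-en-1-one, both C4 epimers (not isolated) | C=C(C)[C@H](CCC(C)(C)O[Si](CC)(CC)CC)CC1=C(O[Si](C(C)C)(C(C)C)C(C)C)C(C(=C)OC)C1=O | intermediate
13 | dienylketene, 5-methoxy-2-[(2R)-5-methyl-2-(prop-1-en-2-yl)-5-(triethylsilyloxy)hexyl]-3-(triisopropylsilyloxy)hexa-1,3,5-trien-1-one (not isolated) | C=C(C)[C@H](CCC(C)(C)O[Si](CC)(CC)CC)CC(=C=O)C(O[Si](C(C)C)(C(C)C)C(C)C)=CC(=C)OC | intermediate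
14 | 5-methoxy-2-[(2R)-5-methyl-2-(prop-1-en-2-yl)-5-(triethylsilyloxy)hexyl]-3-(triisopropylsilyloxy)cyclohexa-2,4-dien-1-one (not isolated) | C=C(C)[C@H](CCC(C)(C)O[Si](CC)(CC)CC)CC1=C(O[Si](C(C)C)(C(C)C)C(C)C)C=C(OC)CC1=O | intermediate
15 | 5-methoxy-2-[(2R)-5-methyl-2-(prop-1-en-2-yl)-5-(triethylsilyloxy)hexyl]-3-(triisopropylsilyloxy)phenol | C=C(C)[C@H](CCC(C)(C)O[Si](CC)(CC)CC)Cc1c(O)cc(OC)cc1O[Si](C(C)C)(C(C)C)C(C)C | intermediate
16 | 5-methoxy-1-(methoxymethoxy)-2-[(2R)-5-methyl-2-(prop-1-en-2-yl)-5-(triethylsilyloxy)hexyl]-3-(triisopropylsilyloxy)benzene | C=C(C)[C@H](CCC(C)(C)O[Si](CC)(CC)CC)Cc1c(OCOC)cc(OC)cc1O[Si](C(C)C)(C(C)C)C(C)C | intermediate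
17 | 2,4-dihydroxybenzaldehyde | O=Cc1ccc(O)cc1O | starting material
18 | 2,4-bis(triisopropylsilyloxy)benzaldehyde | O=Cc1ccc(O[Si](C(C)C)(C(C)C)C(C)C)cc1O[Si](C(C)C)(C(C)C)C(C)C | intermediate
19 | (E)-3-[2,4-bis(triisopropylsilyloxy)phenyl]-N-methoxy-N-methylprop-2-enamide | CON(C)C(=O)/C=C/c1ccc(O[Si](C(C)C)(C(C)C)C(C)C)cc1O[Si](C(C)C)(C(C)C)C(C)C | intermediate
20 | aryllithium, C4a-lithio derivative of 16, lithium between OMOM and OMe (not isolated) | C=C(C)[C@H](CCC(C)(C)O[Si](CC)(CC)CC)Cc1c(OCOC)c([Li])c(OC)cc1O[Si](C(C)C)(C(C)C)C(C)C | intermediate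
21 | tetrahedral lithium adduct of 20 with 19, lithium alkoxide of the N-methoxy-N-methyl hemiaminal (not isolated) | C=C(C)[C@H](CCC(C)(C)O[Si](CC)(CC)CC)Cc1c(OCOC)c(C(O[Li])(N(C)OC)/C=C/c2ccc(O[Si](C(C)C)(C(C)C)C(C)C)cc2O[Si](C(C)C)(C(C)C)C(C)C)c(OC)cc1O[Si](C(C)C)(C(C)C)C(C)C | intermediate
22 | (E)-3-[2,4-bis(triisopropylsilyloxy)phenyl]-1-{6-methoxy-2-(methoxymethoxy)-3-[(2R)-5-methyl-2-(prop-1-en-2-yl)-5-(triethylsilyloxy)hexyl]-4-(triisopropylsilyloxy)phenyl}prop-2-en-1-one | C=C(C)[C@H](CCC(C)(C)O[Si](CC)(CC)CC)Cc1c(OCOC)c(C(=O)/C=C/c2ccc(O[Si](C(C)C)(C(C)C)C(C)C)cc2O[Si](C(C)C)(C(C)C)C(C)C)c(OC)cc1O[Si](C(C)C)(C(C)C)C(C)C | intermediate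
23 | {(2R,3S)-3-[2,4-bis(triisopropylsilyloxy)phenyl]oxiran-2-yl}{6-methoxy-2-(methoxymethoxy)-3-[(2R)-5-methyl-2-(prop-1-en-2-yl)-5-(triethylsilyloxy)hexyl]-4-(triisopropylsilyloxy)phenyl}methanone | C=C(C)[C@H](CCC(C)(C)O[Si](CC)(CC)CC)Cc1c(OCOC)c(C(=O)[C@@H]2O[C@H]2c3ccc(O[Si](C(C)C)(C(C)C)C(C)C)cc3O[Si](C(C)C)(C(C)C)C(C)C)c(OC)cc1O[Si](C(C)C)(C(C)C)C(C)C | intermediate
24 | TES-free epoxide, as 23 but with the free tertiary alcohol (not isolated) | C=C(C)[C@H](CCC(C)(C)O)Cc1c(OCOC)c(C(=O)[C@@H]2O[C@H]2c3ccc(O[Si](C(C)C)(C(C)C)C(C)C)cc3O[Si](C(C)C)(C(C)C)C(C)C)c(OC)cc1O[Si](C(C)C)(C(C)C)C(C)C | intermediate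
25 | phenol epoxide, as 24 but with the free C8a phenol in place of OMOM (not isolated) | C=C(C)[C@H](CCC(C)(C)O)Cc1c(O)c(C(=O)[C@@H]2O[C@H]2c3ccc(O[Si](C(C)C)(C(C)C)C(C)C)cc3O[Si](C(C)C)(C(C)C)C(C)C)c(OC)cc1O[Si](C(C)C)(C(C)C)C(C)C | intermediate
26 | (2R,3R)-2-[2,4-bis(triisopropylsilyloxy)phenyl]-3-hydroxy-8-[(2R)-5-hydroxy-5-methyl-2-(prop-1-en-2-yl)hexyl]-5-methoxy-7-(triisopropylsilyloxy)chroman-4-one | C=C(C)[C@H](CCC(C)(C)O)Cc1c(O[Si](C(C)C)(C(C)C)C(C)C)cc(OC)c2c1O[C@H](c1ccc(O[Si](C(C)C)(C(C)C)C(C)C)cc1O[Si](C(C)C)(C(C)C)C(C)C)[C@@H](O)C2=O | intermediate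
27 | (2R,3R)-2-(2,4-dihydroxyphenyl)-3,7-dihydroxy-8-[(2R)-5-hydroxy-5-methyl-2-(prop-1-en-2-yl)hexyl]-5-methoxychroman-4-one (CID44584091) | C=C(C)[C@H](CCC(C)(C)O)Cc1c(O)cc(OC)c2c1O[C@H](c1ccc(O)cc1O)[C@@H](O)C2=O | target

Total step count: 14.
Longest linear sequence: 11 steps (steps 1, 2, 3, 4, 5, 7, 8, 11, 12, 13, 14, from 1 to 27).

Steps most likely to fail

1. Step 7. The donor-substituted cyclobutenone may resist thermal ring opening, or its vinylketene may dimerise or acylate the product phenol faster than the ynol ether captures it. Fallback, setting out from 8 and coming back at 15: the same vinylketene 11 is generated at or below room temperature by 1,4-dehydrochlorination instead of electrocyclic opening. (E)-3-Methoxybut-2-enoyl chloride F1, made from commercial (E)-3-methoxybut-2-enoic acid with (COCl)2 and catalytic DMF, is added slowly to 8 and Et3N in CH2Cl2 at 0 °C. The ketene–siloxyalkyne [2+2], known for ketenes made from acid chlorides, should give vinylcyclobutenone 12, which is then warmed on its own in toluene (80 °C) to run the ring-opening and 6π-closure cascade to 15. This separates ketene generation from the thermal stage.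

2. Step 12. Peroxide addition to the congested enone, whose carbonyl is twisted out of the plane of the fully substituted ring A, may be slow or show poor facial selectivity. Fallback, setting out from 18 and 16 and coming back at 23: the epoxide is installed on the ring B fragment by reagent control before the fragments are joined. Wittig reaction of 18 with Ph3P=CHCO2Et gives ethyl (E)-3-[2,4-bis(triisopropylsilyloxy)phenyl]prop-2-enoate F2, and i-Bu2AlH reduction gives (E)-3-[2,4-bis(triisopropylsilyloxy)phenyl]prop-2-en-1-ol F3. Sharpless asymmetric epoxidation (Ti(O-i-Pr)4, L-(+)-diethyl tartrate, t-BuOOH, 4 Å molecular sieves, CH2Cl2, −20 °C) should give the (2S,3S)-epoxy alcohol F4. Parikh–Doering oxidation (SO3·pyridine, DMSO, i-Pr2NEt) gives the (2R,3S)-epoxy aldehyde F5; the spatial arrangement is unchanged and only the descriptor at C2 switches with the priority order. Aryllithium 20, made from 16 as in step 11, adds to F5 at −78 °C to give the epoxy carbinol F6 as a mixture of carbinol epimers. Dess–Martin oxidation (NaHCO3 buffer) removes that centre and returns epoxy ketone 23.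

3. Step 13. During acid unmasking, 5-exo opening at the α-carbon or aroyl migration may compete with the 6-endo closure, and the liberated tertiary alcohol or the isopropenyl group may solvolyse. Fallback, setting out from 23 and coming back at 27: bond cleavage and ring closure are separated by the thiol protocol known for methoxymethyl-protected chalcone epoxides. BnSH and SnCl4 in CH2Cl2 at −20 °C open the epoxide at the benzylic carbon and remove the MOM group in the same operation, giving the α-hydroxy β-benzylsulfanyl ketone F7 (α-carbon unchanged, β-carbon as a mixture). The thiophilic salt AgBF4 (CH2Cl2, 0 °C) then ionises the C–S bond, and the free C8a phenol closes ring C to the trans-flavanonol F8, which still carries the tertiary TES ether. The reagents of step 14, applied at room temperature so that the TES ether is cleaved as well, give 27.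

Further compounds

F1 | step 7 | (E)-3-methoxybut-2-enoyl chloride | CO/C(C)=C/C(=O)Cl
F2 | step 12 | ethyl (E)-3-[2,4-bis(triisopropylsilyloxy)phenyl]prop-2-enoate | CCOC(=O)/C=C/c1ccc(O[Si](C(C)C)(C(C)C)C(C)C)cc1O[Si](C(C)C)(C(C)C)C(C)C
F3 | step 12 | (E)-3-[2,4-bis(triisopropylsilyloxy)phenyl]prop-2-en-1-ol | OC/C=C/c1ccc(O[Si](C(C)C)(C(C)C)C(C)C)cc1O[Si](C(C)C)(C(C)C)C(C)C
F4 | step 12 | {(2S,3S)-3-[2,4-bis(triisopropylsilyloxy)phenyl]oxiran-2-yl}methanol | OC[C@@H]1O[C@H]1c2ccc(O[Si](C(C)C)(C(C)C)C(C)C)cc2O[Si](C(C)C)(C(C)C)C(C)C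
F5 | step 12 | (2R,3S)-3-[2,4-bis(triisopropylsilyloxy)phenyl]oxirane-2-carbaldehyde | O=C[C@@H]1O[C@H]1c2ccc(O[Si](C(C)C)(C(C)C)C(C)C)cc2O[Si](C(C)C)(C(C)C)C(C)C
F6 | step 12 | {(2S,3S)-3-[2,4-bis(triisopropylsilyloxy)phenyl]oxiran-2-yl}{6-methoxy-2-(methoxymethoxy)-3-[(2R)-5-methyl-2-(prop-1-en-2-yl)-5-(triethylsilyloxy)hexyl]-4-(triisopropylsilyloxy)phenyl}methanol, both carbinol epimers | C=C(C)[C@H](CCC(C)(C)O[Si](CC)(CC)CC)Cc1c(OCOC)c(C(O)[C@@H]2O[C@H]2c3ccc(O[Si](C(C)C)(C(C)C)C(C)C)cc3O[Si](C(C)C)(C(C)C)C(C)C)c(OC)cc1O[Si](C(C)C)(C(C)C)C(C)C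
F7 | step 13 | (2S)-3-(benzylsulfanyl)-3-[2,4-bis(triisopropylsilyloxy)phenyl]-2-hydroxy-1-{2-hydroxy-6-methoxy-3-[(2R)-5-methyl-2-(prop-1-en-2-yl)-5-(triethylsilyloxy)hexyl]-4-(triisopropylsilyloxy)phenyl}propan-1-one, both C3 epimers | C=C(C)[C@H](CCC(C)(C)O[Si](CC)(CC)CC)Cc1c(O)c(C(=O)[C@H](O)C(SCc2ccccc2)c3ccc(O[Si](C(C)C)(C(C)C)C(C)C)cc3O[Si](C(C)C)(C(C)C)C(C)C)c(OC)cc1O[Si](C(C)C)(C(C)C)C(C)C
F8 | step 13 | (2R,3R)-2-[2,4-bis(triisopropylsilyloxy)phenyl]-3-hydroxy-5-methoxy-8-[(2R)-5-methyl-2-(prop-1-en-2-yl)-5-(triethylsilyloxy)hexyl]-7-(triisopropylsilyloxy)chroman-4-one | C=C(C)[C@H](CCC(C)(C)O[Si](CC)(CC)CC)Cc1c(O[Si](C(C)C)(C(C)C)C(C)C)cc(OC)c2c1O[C@H](c1ccc(O[Si](C(C)C)(C(C)C)C(C)C)cc1O[Si](C(C)C)(C(C)C)C(C)C)[C@@H](O)C2=O
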